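## The problem

Compound 37, methyl 20-oxolabda-8(17),13-dien-16,15-olid-19-oate as its (4S,5R,9S,10S) enantiomer, is a trans-decalin whose ring A holds two quaternary carbons in a 1,3-relationship: C4 with methyl C18 and the C19 methyl ester, and the ring-fusion carbon C10 with the C20 aldehyde. C19 and C20 are axial on the same face, C5–H lies on the other, and ring B carries the 8(17)-methylene next to C9, whose equatorial two-carbon chain ends in an α-substituted butenolide (C13 to C16). Four stereocentres must be set (C4, C5, C9, C10), three of them contiguous and two quaternary, so they are best built on one another. C5 can be made first by catalysis in an open chain and can then dictate C4 if a temporary centre at C1 relays it; the C4 carboxyl can then choose between two identical one-carbon arms on C10, and the finished trans-fused frame can finally control C9. The fragile groups are the butenolide (hydroxide, hydride, strong base), the 1,1-disubstituted alkene (acid moves it into the ring, hydrogenation removes it) and the C19 ester/C20 aldehyde pair, which at the alcohol/ester stage re-closes to a δ-lactone, so these must appear late and in a fixed order. The feature that opens the route is that C4 bears a carboxyl carbon and is joined to C10 through C3–C2–C1. If C19 is held as a δ-lactone on an oxygen at C1, and C1 carries a vinyl group (the future C2 and C3), the lactone enolate and the allyl unit form a 1,5-diene array. A [3,3] shift then makes C3–C4, closes ring A and returns C19 as a free acid on the new quaternary centre.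

## Retrosynthesis

**C12–C13.** Target 37 is cut between C12 and C13 into iodo aldehyde 31 and the sulfur-stabilised lactone 34, with sulfide 35 and sulfoxide 36 as the links. The butenolide cannot survive the hydroxide that must open the C19–O–C20 lactone, so it has to come last. An oxidative unmasking of the unsaturated lactone at the end would favour the wrong regioisomer, whereas alkylating the enolate of 34 and eliminating the sulfoxide into the ring gives the C13=C14 isomer. The precursor loses a ring and needs no new stereocontrol. The forward alkylation must tolerate the C20 aldehyde, which is non-enolisable and neopentyl.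

**C19/C20 oxidation pattern.** No skeletal bond is cut between 31 and lactone alcohol 27. Iodide 30 and diol ester 29 trace the ester and aldehyde back to a δ-lactone joining C19 to the C20 oxygen. Keeping this lactone until ring B is finished protects both groups through radical and hydrogenation steps. The forward sequence must open a hindered lactone without re-closure and activate only the unhindered C12 hydroxyl.

**C8–C9 (ring B).** Lactone 27 is cut at C8–C9 to enyne 24, by way of vinylstannane 25. A closure that starts from a radical centred on C9 was set aside, because that radical would be homoallylic to the C1=C2 alkene and open to a 1,2-vinyl shift, and because no two-carbon nucleophile would bring an oxygen at C12. Closing ring B by carbonyl chemistry at C8 would cost extra steps. Letting a stannyl radical add to the terminal alkyne of 24 makes a C8 vinyl radical that attacks C9; this leaves C12 as a primary alcohol and masks the methylene as a vinylstannane that outlasts saturation of C1=C2. The precursor has one ring and one stereocentre fewer. The forward step must close 6-exo through a chair.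

**C9=C11 and the C9 arm.** Allylic alcohol 24 comes from aldehyde 22 and phosphonium salt 23 by Wittig olefination, and 22 from alcohol 21. A non-stabilised oxido ylide is chosen because it reaches the neopentyl aldehyde and gives the alcohol oxidation level at C12 directly, which an ester-based olefination would not do in the presence of the lactone.

**C19–O–C20 lactone.** Opening lactone 21 leads back to acid 18, in which C10 carries two identical arms tied as an acetonide and is no longer stereogenic. This is the main simplification after the key step. The forward reaction relies on geometry alone: only the arm cis to the carboxyl can lactonise, so that arm becomes C20 and the other C9. A cyclic ketal is preferred to two benzyl-type ethers because it costs one reagent and leaves in the lactonisation flask.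

**C3–C4 (key step, ring A).** Acid 18 is cut at C3–C4 with re-formation of C1–O, giving silyl ketene acetal 16 of vinyl lactone 15. Against an intermolecular alkylation or a Diels–Alder construction of ring A, this cut forms the quaternary C4 intramolecularly and takes its configuration from C1 and C5. The forward reaction needs a vinyl group trans to the C5 chain and clean O-silylation.

**Lactone and C1.** Lactone 15 opens to hydroxy thioester 14, which comes from vinyl ketone 13 by reagent-controlled reduction. Ketone 13 comes from allylic alcohol 12, and 12 from aldehyde 10 and vinylmagnesium bromide 11. Reduction is preferred to a direct stereoselective vinyl addition because C10 carries two identical arms and gives no useful substrate bias.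

**C10 arms.** Aldehyde 10 comes from diol 9, which arises from aldehyde 7 and two molecules of formaldehyde 8 by double aldol addition. This makes C10 quaternary in one operation from the α-methylene group that the conjugate addition leaves behind.

**C4–C5.** Aldehyde 7 is cut at C4–C5 into enal 4 and silyl ketene thioacetal 6 (from thioester 5). Iminium catalysis sets C5 as the only stereocentre that has to be bought from a catalyst. Enal 4 comes from aldehyde 2 and ylide 3, and 2 from alcohol 1.

## Roads not taken

Alternative 1: The C9–C11 bond is cut. Glyoxylate ester A1, a Δ8 decalin that carries the glyoxylate on its C20 oxygen, would undergo a Lewis-acid-promoted intramolecular carbonyl-ene reaction. The aldehyde carbon adds to C9 while a C17 hydrogen moves to oxygen, and the product is hydroxy δ-lactone A2 with the 8(17)-methylene in place.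
- Merits: the tether delivers C11 to the correct face of C9, and the methylene appears without tin or a masked alkene. In both respects it is better than the chosen plan, whose C9 rests on a chair preference in a radical closure.
- Weak points: A1 already contains C4, C5 and C10, so the harder half of the problem is untouched. Hydrogen transfer from C7 instead of C17 would leave the double bond inside ring B. The C11 carbinol of A2 must be removed, and C12 arrives as a lactone carbonyl tied to C20, so reduction and differentiation steps follow.
- The chosen plan offers in return a defined origin for the C4/C5/C10 triad and a C12 at the right oxidation level.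

Alternative 2: C5–C10 and C8–C9 are cut together. Acyclic (E)-α-formyl trienal A3 would close rings A and B in one intramolecular Diels–Alder reaction to the trans-fused adduct A4.
- Merits: two rings and three stereocentres in one step, with C20 already an aldehyde. In ring-forming economy this is superior to the chosen plan.
- Weak points: the quaternary C4 of A3 must be made enantioselectively in an open chain and is then the only control element. Its methyl and ester groups differ little in size, so the facial sense of the cycloaddition relative to C4 is insecure. A4 has the wrong C9 configuration and an allylic silyl ether and ring alkene that need about five steps to become the 8(17)-methylene, although C9 could be corrected by epimerisation once C8 is oxidised.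
- The chosen plan answers the C4/C5 relationship with a tether-enforced suprafacial shift (16 to 17) instead of a steric preference.

Alternative 3: C7–C8 and C9–C10 are cut. Allenoate ester A5, a vinylcyclohexene whose C20 oxygen is acylated by buta-2,3-dienoic acid, would undergo an intramolecular Diels–Alder reaction across the internal allene bond. The product would be tricycle A6 with ring B, the methylene and a γ-lactone.
- Merits: the methylene comes straight from the allene, and the tether forces C11 and C20 onto the same face, which is the correct C9/C10 relationship. On this point it is better than the chosen plan.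
- Weak points: the diene terminus C10 of A5 is fully substituted and flanked by quaternary C4, so the cycloaddition should be slow. The C5=C6 alkene left in A6 must be reduced from one face in the presence of a more reactive free methylene. C11 is a carbonyl on C9 and has to be reduced and extended. C4 is again the only pre-existing stereocentre.
- The chosen plan also has an alkene to saturate (C1=C2), but its competitor there is a hindered trisubstituted vinylstannane, and C5 is set before any ring exists.

Key step: step 11

## Route

Remark: atom labels C1–C20 follow the labdane numbering of 37. The carbon α to C19 (labdane C4) is carried as an epimeric pair from 7 to 15 and is planarised in 16, so its configuration there is immaterial.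

Step 1
Reactants: 1 5-(trimethylsilyl)pent-4-yn-1-ol
Product: 2 5-(trimethylsilyl)pent-4-ynal
Conditions: PhI(OAc)2, 2,2,6,6-tetramethylpiperidin-1-oxyl (10 mol %), CH2Cl2, 23 °C
Reagents that add atoms: none
Why: Oxoammonium-mediated alcohol oxidation stops at the aldehyde and leaves the silyl alkyne untouched.

Step 2
Reactants: 2 5-(trimethylsilyl)pent-4-ynal; 3 (triphenyl-λ5-phosphanylidene)acetaldehyde
Product: 4 (2E)-7-(trimethylsilyl)hept-2-en-6-ynal
Conditions: toluene, 80 °C
Reagents that add atoms: none
Why: Wittig olefination with the stabilised formylmethylene ylide should give the (E)-enal, the saturated aldehyde reacting faster than the conjugated product.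

Step 3
Reactants: 5 S-ethyl propanethioate
Product: 6 [(1Z)-1-(ethylsulfanyl)prop-1-en-1-yl]oxy(trimethyl)silane
Conditions: LiN(i-Pr)2, THF, −78 °C; Me3SiCl, −78 to 0 °C
Reagents that add atoms: chlorotrimethylsilane, C[Si](C)(C)Cl
Why: Kinetic enolisation and O-silylation give the silyl ketene thioacetal; its geometry does not matter because the α-carbon is planarised again in step 11.

Step 4
Reactants: 4 (2E)-7-(trimethylsilyl)hept-2-en-6-ynal; 6 silyl ketene thioacetal
Product: 7 S-ethyl (3R)-2-methyl-3-(2-oxoethyl)-7-(trimethylsilyl)hept-6-ynethioate (C2 epimers)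
Conditions: (2S,5S)-5-benzyl-2-tert-butyl-3-methylimidazolidin-4-one·Cl3CCO2H (20 mol %), i-PrOH (2 equiv), CH2Cl2, −60 °C
Reagents that add atoms: none
Why: Organocatalytic Mukaiyama–Michael addition through the (E)-iminium ion of 4; the benzyl group of the (2S,5S)-imidazolidinone shields one face so that the nucleophile should add to the other and set C5 (chain carbon 3) as R, with 1,4- rather than 1,2-addition under iminium activation.

Step 5
Reactants: 7 aldehyde thioester; 8 formaldehyde
Product: 9 S-ethyl (3S)-3-(2-formyl-1,3-dihydroxypropan-2-yl)-2-methyl-7-(trimethylsilyl)hept-6-ynethioate (C2 epimers)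
Conditions: 37% aq. CH2O (5 equiv), Et3N (0.3 equiv), THF, 35 °C
Reagents that add atoms: formaldehyde (second equivalent), C=O
Why: Two successive amine-catalysed crossed aldol additions, each taking up one molecule of formaldehyde at the α-carbon of the aldehyde; after the second, C10 is quaternary, so dehydration and further enolisation are impossible, and without strong base no Cannizzaro reduction is expected (the descriptor at chain carbon 3 changes only because priorities change).

Step 6
Reactants: 9 diol aldehyde
Product: 10 S-ethyl (3S)-3-(5-formyl-2,2-dimethyl-1,3-dioxan-5-yl)-2-methyl-7-(trimethylsilyl)hept-6-ynethioate (C2 epimers)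
Conditions: Me2C(OMe)2, pyridinium p-toluenesulfonate (5 mol %), acetone, 23 °C
Reagents that add atoms: 2,2-dimethoxypropane, COC(C)(C)OC
Why: Acid-catalysed transketalisation closes the six-membered dioxane on the 1,3-diol; the neopentyl aldehyde is too hindered to be acetalised under these conditions.

Step 7
Reactants: 10 dioxane aldehyde; 11 vinylmagnesium bromide
Product: 12 S-ethyl (3S)-3-[5-(1-hydroxyprop-2-en-1-yl)-2,2-dimethyl-1,3-dioxan-5-yl]-2-methyl-7-(trimethylsilyl)hept-6-ynethioate (carbinol and C2 epimers)
Conditions: THF, −78 °C; AcOH quench at −78 °C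
Reagents that add atoms: none
Why: Grignard 1,2-addition; at −78 °C the aldehyde should outrun the α-branched thioester, and the cold acidic quench keeps the alkoxide from acylating on C19; both C1 epimers are acceptable because C1 is reset in step 9.

Step 8
Reactants: 12 allylic alcohol
Product: 13 S-ethyl (3S)-3-[2,2-dimethyl-5-(prop-2-enoyl)-1,3-dioxan-5-yl]-2-methyl-7-(trimethylsilyl)hept-6-ynethioate (C2 epimers)
Conditions: Dess–Martin periodinane, NaHCO3, CH2Cl2, 0 to 23 °C
Reagents that add atoms: none
Why: Buffered Dess–Martin oxidation converts the allylic alcohol into the vinyl ketone without touching thioester, ketal or alkyne.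

Step 9
Reactants: 13 vinyl ketone
Product: 14 S-ethyl (3S)-3-{5-[(1R)-1-hydroxyprop-2-en-1-yl]-2,2-dimethyl-1,3-dioxan-5-yl}-2-methyl-7-(trimethylsilyl)hept-6-ynethioate (C2 epimers)
Conditions: (S)-1-methyl-3,3-diphenyltetrahydro-1H,3H-pyrrolo[1,2-c][1,3,2]oxazaborole (0.5 equiv), catecholborane, toluene, −78 °C
Reagents that add atoms: none
Why: Corey–Bakshi–Shibata reduction; the fully substituted C10 acts as the large and the vinyl group as the small substituent, so the (S)-oxazaborolidine should deliver hydride to give the 1R carbinol, and catecholborane at −78 °C reduces 1,2 and spares thioester and alkyne.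

Step 10
Reactants: 14 (1R)-hydroxy thioester
Product: 15 (7R,11S)-7-ethenyl-3,3,10-trimethyl-11-[4-(trimethylsilyl)but-3-yn-1-yl]-2,4,8-trioxaspiro[5.5]undecan-9-one (epimers at ring carbon 10 = labdane C4; vinyl trans to the butynyl chain)
Conditions: NaH, THF, 0 to 23 °C
Reagents that add atoms: none
Why: Intramolecular acyl substitution: the C1 alkoxide attacks the thioester through a six-membered transition state and expels ethanethiolate, giving the δ-lactone without touching C1 or C5.

Step 11
Reactants: 15 vinyl δ-lactone
Product: 18 (7R,8S)-3,3,8-trimethyl-7-[4-(trimethylsilyl)but-3-yn-1-yl]-2,4-dioxaspiro[5.5]undec-10-ene-8-carboxylic acid, via silyl ketene acetal 16 (not isolated), via silyl ester 17 (not isolated)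
Conditions: LiN(i-Pr)2, THF/DMPU, −78 °C; t-BuMe2SiCl, −78 to 23 °C; toluene, 110 °C; then AcOH/THF/H2O, 23 °C
Reagents that add atoms: none
Why: LiN(i-Pr)2 removes the C4 proton of either epimer of 15 and t-BuMe2SiCl traps the enolate on oxygen as ketene acetal 16, whose geometry is fixed by the ring. On heating, 16 undergoes an Ireland–Claisen [3,3]-sigmatropic shift in which C3 bonds to C4 while C1–O breaks, so the six-membered lactone is exchanged for carbocyclic ring A with a C1=C2 alkene and C19 is released as silyl ester 17. The closest known reaction type is the Claisen carbocyclisation of silyl ketene acetals of 6-alkenyl δ-lactones to cyclohex-3-enecarboxylic acids. Ring A closes as a six-membered ring through a boat, bicyclo[2.2.2]octene-like transition state, because four atoms of the pericyclic array (C4, C19, O, C1) are held in the lactone. The new quaternary stereocentre C4 is controlled by C1: the vinyl group can reach only the face of C4 on which it sits, and since it is trans to the C5 chain the carboxyl ends up cis to that chain, as 37 requires. The step needs O- rather than C-silylation, which a bulky silyl chloride with DMPU on a fully substituted enolate carbon should secure, and rearrangement rather than decomposition, which the enforced proximity and the unhindered CH2 terminus favour. Aqueous acetic acid then cleaves the silyl ester to acid 18 and leaves the acetonide and the silyl alkyne in place.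

Step 12
Reactants: 18 cyclohexene acid
Product: 21 (1S,5R,9R)-9-(but-3-yn-1-yl)-5-(hydroxymethyl)-1-methyl-3-oxabicyclo[3.3.1]non-6-en-2-one, via desilylated carboxylate 19 (not isolated), via diol acid 20 (not isolated)
Conditions: K2CO3, MeOH, 23 °C; then 2 M aq. HCl, THF, 40 °C
Reagents that add atoms: none
Why: Methanolic carbonate removes the alkynyl silyl group; aqueous acid then hydrolyses the acetonide and the carboxyl lactonises onto the hydroxymethyl arm cis to it, the trans arm being out of reach, which makes C10 stereogenic and defines the lactone arm as C20 and the free arm as C9.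

Step 13
Reactants: 21 hydroxy lactone
Product: 22 (1S,5S,9R)-9-(but-3-yn-1-yl)-1-methyl-2-oxo-3-oxabicyclo[3.3.1]non-6-ene-5-carbaldehyde
Conditions: Dess–Martin periodinane, NaHCO3, CH2Cl2, 23 °C
Reagents that add atoms: none
Why: Dess–Martin oxidation of the neopentyl primary alcohol gives a non-enolisable aldehyde at C9.

Step 14
Reactants: 22 lactone aldehyde; 23 (2-hydroxyethyl)triphenylphosphonium bromide
Product: 24 (1S,5S,9R)-9-(but-3-yn-1-yl)-5-[(1E)-3-hydroxyprop-1-en-1-yl]-1-methyl-3-oxabicyclo[3.3.1]non-6-en-2-one
Conditions: n-BuLi (2 equiv per 23), THF, −78 to 0 °C; then 22, −78 to 23 °C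
Reagents that add atoms: none
Why: Wittig olefination with the β-oxido ylide from 23; a non-stabilised ylide is reactive enough for the neopentyl aldehyde and gives the allylic alcohol directly, and the alkene geometry is immaterial because C11 becomes sp3 in step 15.

Step 15
Reactants: 24 enyne allylic alcohol
Product: 25 (4S,5R,9R,10R)-12-hydroxy-17-(tributylstannyl)-13,14,15,16-tetranorlabda-1,8(17)-dien-19,20-olide (E/Z at C8=C17)
Conditions: Bu3SnH (1.3 equiv), 2,2′-azobis(2-methylpropanenitrile) (0.2 equiv), benzene (0.02 M), 80 °C
Reagents that add atoms: tributylstannane, CCCC[SnH](CCCC)CCCC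
Why: Stannyl-radical-mediated enyne cyclisation: the tin radical adds to the terminal alkyne carbon C17, the C8 vinyl radical closes 6-exo-trig onto C9 and the C11 radical is reduced; a chair transition state on the lactone-locked ring A with the C11 branch equatorial should set C9 with its hydrogen axial, and C1=C2 is out of reach because the lactone holds the C5 chain equatorial.

Step 16
Reactants: 25 vinylstannane diene
Product: 27 (4S,5R,9S,10S)-12-hydroxy-13,14,15,16-tetranorlabd-8(17)-en-19,20-olide, via dihydro stannane 26 (not isolated)
Conditions: H2 (1 atm), RhCl(PPh3)3 (10 mol %), benzene/EtOH, 23 °C; then HCl (1 M in Et2O, 1.2 equiv), CH2Cl2, 0 °C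
Reagents that add atoms: none
Why: RhCl(PPh3)3 hydrogenates the cis-disubstituted ring alkene much faster than the hindered trisubstituted vinylstannane; ipso-protodestannylation then releases the 8(17)-methylene through a β-stannyl cation without allowing the double bond to migrate.

Step 17
Reactants: 27 lactone alcohol
Product: 29 methyl (4S,5R,9S,10S)-12,20-dihydroxy-13,14,15,16-tetranorlabd-8(17)-en-19-oate, via potassium carboxylate 28 (not isolated)
Conditions: KOH, MeOH/H2O, 70 °C; evaporation; MeI, DMF, 23 °C
Reagents that add atoms: potassium hydroxide, [K+].[OH-]; iodomethane, CI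
Why: Saponification of the hindered lactone followed by SN2 O-alkylation of the carboxylate gives the methyl ester without acid, so the 1,3-diaxial hydroxy ester should not re-close.

Step 18
Reactants: 29 diol ester
Product: 30 methyl (4S,5R,9S,10S)-20-hydroxy-12-iodo-13,14,15,16-tetranorlabd-8(17)-en-19-oate
Conditions: I2, PPh3, imidazole, CH2Cl2, 0 °C
Reagents that add atoms: iodine, II
Why: Appel-type iodination proceeds by SN2 displacement and should select the unhindered C12 hydroxyl, the neopentyl C20 hydroxyl being inert to backside attack.

Step 19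
Reactants: 30 iodo alcohol
Product: 31 methyl (4S,5R,9S,10S)-12-iodo-20-oxo-13,14,15,16-tetranorlabd-8(17)-en-19-oate
Conditions: Dess–Martin periodinane, NaHCO3, CH2Cl2, 23 °C
Reagents that add atoms: none
Why: Dess–Martin oxidation converts the neopentyl C20 alcohol into the aldehyde and tolerates the primary iodide, the ester and the alkene.

Step 20
Reactants: 32 3-bromooxolan-2-one; 33 benzenethiol
Product: 34 3-(phenylsulfanyl)oxolan-2-one (racemic)
Conditions: Et3N, CH2Cl2, 0 to 23 °C
Reagents that add atoms: none
Why: SN2 displacement of the activated α-bromide by thiolate.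

Step 21
Reactants: 31 iodo aldehyde; 34 3-(phenylsulfanyl)oxolan-2-one
Product: 35 methyl (4S,5R,9S,10S)-20-oxo-13-(phenylsulfanyl)labd-8(17)-en-16,15-olid-19-oate (C13 epimers)
Conditions: NaN(SiMe3)2, THF/DMPU, −78 °C (enolate of 34); then 31, −78 to 0 °C
Reagents that add atoms: none
Why: SN2 alkylation of the sulfur-stabilised lactone enolate by the primary iodide; neither the C19 ester nor the C20 aldehyde is enolisable, aldol addition to the hindered aldehyde is reversible, and the new C13 centre is destroyed in step 22.

Step 22
Reactants: 35 sulfide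
Product: 37 methyl (4S,5R,9S,10S)-20-oxolabda-8(17),13-dien-16,15-olid-19-oate, via sulfoxide 36 (not isolated)
Conditions: 3-chloroperoxybenzoic acid (1.0 equiv), CH2Cl2, −78 °C; then CaCO3, toluene, 110 °C
Reagents that add atoms: none
Why: Sulfide oxidation at −78 °C is far faster than epoxidation of the 1,1-disubstituted alkene or Baeyer–Villiger attack on the aldehyde; thermal syn-elimination of the sulfoxide into the ring gives the endocyclic C13=C14 butenolide, as is usual for α-alkyl-α-sulfinyl γ-lactones.

## Compound list

1 | 5-(trimethylsilyl)pent-4-yn-1-ol | C[Si](C)(C)C#CCCCO | starting material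
2 | 5-(trimethylsilyl)pent-4-ynal | C[Si](C)(C)C#CCCC=O | intermediate
3 | (triphenyl-λ5-phosphanylidene)acetaldehyde | O=CC=P(c1ccccc1)(c1ccccc1)c1ccccc1 | starting material
4 | (2E)-7-(trimethylsilyl)hept-2-en-6-ynal | C[Si](C)(C)C#CCC/C=C/C=O | intermediate
5 | S-ethyl propanethioate | CCSC(=O)CC | starting material
6 | [(1Z)-1-(ethylsulfanyl)prop-1-en-1-yl]oxy(trimethyl)silane | C/C=C(\SCC)O[Si](C)(C)C | intermediate
7 | S-ethyl (3R)-2-methyl-3-(2-oxoethyl)-7-(trimethylsilyl)hept-6-ynethioate (C2 epimers) | CCSC(=O)C(C)[C@@H](CC=O)CCC#C[Si](C)(C)C | intermediate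
8 | formaldehyde | C=O | starting material
9 | S-ethyl (3S)-3-(2-formyl-1,3-dihydroxypropan-2-yl)-2-methyl-7-(trimethylsilyl)hept-6-ynethioate (C2 epimers) | CCSC(=O)C(C)[C@@H](C(CO)(CO)C=O)CCC#C[Si](C)(C)C | intermediate
10 | S-ethyl (3S)-3-(5-formyl-2,2-dimethyl-1,3-dioxan-5-yl)-2-methyl-7-(trimethylsilyl)hept-6-ynethioate (C2 epimers) | CCSC(=O)C(C)[C@@H](C1(C=O)COC(C)(C)OC1)CCC#C[Si](C)(C)C | intermediate
11 | vinylmagnesium bromide | C=C[Mg]Br | starting material
12 | S-ethyl (3S)-3-[5-(1-hydroxyprop-2-en-1-yl)-2,2-dimethyl-1,3-dioxan-5-yl]-2-methyl-7-(trimethylsilyl)hept-6-ynethioate (carbinol and C2 epimers) | CCSC(=O)C(C)[C@@H](C1(C(O)C=C)COC(C)(C)OC1)CCC#C[Si](C)(C)C | intermediate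
13 | S-ethyl (3S)-3-[2,2-dimethyl-5-(prop-2-enoyl)-1,3-dioxan-5-yl]-2-methyl-7-(trimethylsilyl)hept-6-ynethioate (C2 epimers) | CCSC(=O)C(C)[C@@H](C1(C(=O)C=C)COC(C)(C)OC1)CCC#C[Si](C)(C)C | intermediate
14 | S-ethyl (3S)-3-{5-[(1R)-1-hydroxyprop-2-en-1-yl]-2,2-dimethyl-1,3-dioxan-5-yl}-2-methyl-7-(trimethylsilyl)hept-6-ynethioate (C2 epimers) | CCSC(=O)C(C)[C@@H](C1([C@H](O)C=C)COC(C)(C)OC1)CCC#C[Si](C)(C)C | intermediate
15 | (7R,11S)-7-ethenyl-3,3,10-trimethyl-11-[4-(trimethylsilyl)but-3-yn-1-yl]-2,4,8-trioxaspiro[5.5]undecan-9-one (epimers at ring carbon 10; vinyl trans to the butynyl chain) | C=C[C@H]1OC(=O)C(C)[C@H](CCC#C[Si](C)(C)C)C12COC(C)(C)OC2 | intermediate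
16 | tert-butyl{[(7R,11R)-7-ethenyl-3,3,10-trimethyl-11-[4-(trimethylsilyl)but-3-yn-1-yl]-2,4,8-trioxaspiro[5.5]undec-9-en-9-yl]oxy}dimethylsilane | C=C[C@H]1OC(O[Si](C)(C)C(C)(C)C)=C(C)[C@H](CCC#C[Si](C)(C)C)C12COC(C)(C)OC2 | intermediate (not isolated)
17 | tert-butyldimethylsilyl (7R,8S)-3,3,8-trimethyl-7-[4-(trimethylsilyl)but-3-yn-1-yl]-2,4-dioxaspiro[5.5]undec-10-ene-8-carboxylate | CC(C)(C)[Si](C)(C)OC(=O)[C@@]1(C)CC=CC2(COC(C)(C)OC2)[C@H]1CCC#C[Si](C)(C)C | intermediate (not isolated)
18 | (7R,8S)-3,3,8-trimethyl-7-[4-(trimethylsilyl)but-3-yn-1-yl]-2,4-dioxaspiro[5.5]undec-10-ene-8-carboxylic acid | OC(=O)[C@@]1(C)CC=CC2(COC(C)(C)OC2)[C@H]1CCC#C[Si](C)(C)C | intermediate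
19 | potassium (7R,8S)-7-(but-3-yn-1-yl)-3,3,8-trimethyl-2,4-dioxaspiro[5.5]undec-10-ene-8-carboxylate | [K+].[O-]C(=O)[C@@]1(C)CC=CC2(COC(C)(C)OC2)[C@H]1CCC#C | intermediate (not isolated)
20 | (1S,6R)-6-(but-3-yn-1-yl)-5,5-bis(hydroxymethyl)-1-methylcyclohex-3-ene-1-carboxylic acid | OC(=O)[C@@]1(C)CC=CC(CO)(CO)[C@H]1CCC#C | intermediate (not isolated)
21 | (1S,5R,9R)-9-(but-3-yn-1-yl)-5-(hydroxymethyl)-1-methyl-3-oxabicyclo[3.3.1]non-6-en-2-one | O=C1OC[C@]2(CO)C=CC[C@@]1(C)[C@@H]2CCC#C | intermediate
22 | (1S,5S,9R)-9-(but-3-yn-1-yl)-1-methyl-2-oxo-3-oxabicyclo[3.3.1]non-6-ene-5-carbaldehyde | O=C1OC[C@]2(C=O)C=CC[C@@]1(C)[C@@H]2CCC#C | intermediate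
23 | (2-hydroxyethyl)triphenylphosphonium bromide | OCC[P+](c1ccccc1)(c1ccccc1)c1ccccc1.[Br-] | starting material
24 | (1S,5S,9R)-9-(but-3-yn-1-yl)-5-[(1E)-3-hydroxyprop-1-en-1-yl]-1-methyl-3-oxabicyclo[3.3.1]non-6-en-2-one | O=C1OC[C@]2(/C=C/CO)C=CC[C@@]1(C)[C@@H]2CCC#C | intermediate
25 | (4S,5R,9R,10R)-12-hydroxy-17-(tributylstannyl)-13,14,15,16-tetranorlabda-1,8(17)-dien-19,20-olide (E/Z mixture at C8=C17) | CCCC[Sn](CCCC)(CCCC)C=C1CC[C@@H]2[C@@]3(COC(=O)[C@@]2(C)CC=C3)[C@H]1CCO | intermediate
26 | (4S,5R,9R,10R)-12-hydroxy-17-(tributylstannyl)-13,14,15,16-tetranorlabd-8(17)-en-19,20-olide (E/Z mixture at C8=C17) | CCCC[Sn](CCCC)(CCCC)C=C1CC[C@@H]2[C@@]3(COC(=O)[C@@]2(C)CCC3)[C@H]1CCO | intermediate (not isolated)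
27 | (4S,5R,9S,10S)-12-hydroxy-13,14,15,16-tetranorlabd-8(17)-en-19,20-olide | C=C1CC[C@@H]2[C@@]3(COC(=O)[C@@]2(C)CCC3)[C@H]1CCO | intermediate
28 | potassium (4S,5R,9S,10S)-12,20-dihydroxy-13,14,15,16-tetranorlabd-8(17)-en-19-oate | C=C1CC[C@@H]2[C@](CO)(CCC[C@]2(C)C(=O)[O-])[C@H]1CCO.[K+] | intermediate (not isolated)
29 | methyl (4S,5R,9S,10S)-12,20-dihydroxy-13,14,15,16-tetranorlabd-8(17)-en-19-oate | C=C1CC[C@@H]2[C@](CO)(CCC[C@]2(C)C(=O)OC)[C@H]1CCO | intermediate
30 | methyl (4S,5R,9S,10S)-20-hydroxy-12-iodo-13,14,15,16-tetranorlabd-8(17)-en-19-oate | C=C1CC[C@@H]2[C@](CO)(CCC[C@]2(C)C(=O)OC)[C@H]1CCI | intermediate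
31 | methyl (4S,5R,9S,10S)-12-iodo-20-oxo-13,14,15,16-tetranorlabd-8(17)-en-19-oate | C=C1CC[C@@H]2[C@](C=O)(CCC[C@]2(C)C(=O)OC)[C@H]1CCI | intermediate
32 | 3-bromooxolan-2-one (racemic) | O=C1OCCC1Br | starting material
33 | benzenethiol | Sc1ccccc1 | starting material
34 | 3-(phenylsulfanyl)oxolan-2-one (racemic) | O=C1OCCC1Sc1ccccc1 | intermediate
35 | methyl (4S,5R,9S,10S)-20-oxo-13-(phenylsulfanyl)labd-8(17)-en-16,15-olid-19-oate (C13 epimers) | C=C1CC[C@@H]2[C@](C=O)(CCC[C@]2(C)C(=O)OC)[C@H]1CCC1(Sc2ccccc2)CCOC1=O | intermediate
36 | methyl (4S,5R,9S,10S)-20-oxo-13-(phenylsulfinyl)labd-8(17)-en-16,15-olid-19-oate (diastereomers at C13 and sulfur) | C=C1CC[C@@H]2[C@](C=O)(CCC[C@]2(C)C(=O)OC)[C@H]1CCC1(S(=O)c2ccccc2)CCOC1=O | intermediate (not isolated)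
37 | methyl (4S,5R,9S,10S)-20-oxolabda-8(17),13-dien-16,15-olid-19-oate; methyl (1S,4aS,5S,8aR)-4a-formyl-1-methyl-6-methylidene-5-[2-(2-oxo-2,5-dihydrofuran-3-yl)ethyl]decahydronaphthalene-1-carboxylate | C=C1CC[C@@H]2[C@](C=O)(CCC[C@]2(C)C(=O)OC)[C@H]1CCC1=CCOC1=O | target

## Step count and least certain steps

Total: 22 steps. Longest linear sequence: 20 steps (1, 2, 4–19, 21, 22). Steps 3 and 20 prepare reagents 6 and 34.

**Step 11 (key step).** Enolisation at the hindered C4 may be incomplete or C-silylation may compete, and the rearrangement may be slow because the vinyl group must turn axial next to the spiro centre in a boat. Unreacted ketene acetal would revert to 15 on work-up.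

**Step 15.** Three processes could intervene: poor facial selectivity at C9 if a boat-like approach competes; leakage to a seven-membered ring by rearrangement of the homoallylic C11 radical when the stannane is dilute; and plain hydrostannation when it is concentrated. The fallback corrects C9 thermodynamically. It sets out from 27 (as a C9 mixture): ozonolysis (O3, then Me2S) gives the 8-oxo-17-nor lactone F1, equilibration with DBU places the C9 chain equatorial, and Wittig methylenation (Ph3P=CH2) returns to 27.

**Step 5.** The second hydroxymethylation at the β-branched carbon may stall, the mono-adduct may dehydrate, or a new hydroxyl may attack the thioester under base. The fallback avoids base. It sets out from 7, which is converted (Me3SiCl, Et3N, NaI, MeCN) into the silyl enol ether F2. Aqueous formaldehyde with Yb(OTf)3 gives the mono(hydroxymethyl) aldehyde F3, renewed silylation gives the bis-silyl derivative F4, and a second Yb(OTf)3-catalysed hydroxymethylation returns to 9.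

**Step 9.** Discrimination between the vinyl group and the quaternary carbon may be insufficient, or some conjugate reduction may occur. The fallback makes the small group linear. It sets out from 10: ethynylmagnesium bromide gives the ethynyl carbinol F5 and Dess–Martin oxidation the ethynyl ketone F6. The same (S)-oxazaborolidine with catecholborane, for which the ethynyl group is unambiguously the small substituent, should give the (1R)-ethynyl carbinol F7. Semi-hydrogenation (H2, Pd/CaCO3 poisoned with Pb(OAc)2 and quinoline) returns to 14.

**Step 17.** The hydroxy ester 29 may re-close to the lactone by transesterification, especially while its diol is being activated in step 18. The fallback shortens the life of the free C20 alcohol. It sets out from 27, which is silylated (i-Pr3SiCl, imidazole) to the silyl ether F8. Saponification and methylation as in step 17 give the hydroxy ester F9, which is oxidised at once (Dess–Martin periodinane) to the aldehyde F10. HF·pyridine gives the hydroxy aldehyde F11, and iodination as in step 18 returns to the route at 31.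

## Further compounds

F1 | step 15 | 8-oxo-17-nor analogue of 27 (C4, C5, C10 as in 27; C9 chain equatorial) | O=C1CC[C@@H]2[C@@]3(COC(=O)[C@@]2(C)CCC3)[C@H]1CCO
F2 | step 5 | trimethylsilyl enol ether of 7 (E/Z mixture; chain carbon 3 as in 7) | CCSC(=O)C(C)[C@@H](C=CO[Si](C)(C)C)CCC#C[Si](C)(C)C
F3 | step 5 | mono(hydroxymethyl) aldehyde from 7 (epimers at the new centre; chain carbon 3 as in 7) | CCSC(=O)C(C)[C@@H](C(CO)C=O)CCC#C[Si](C)(C)C
F4 | step 5 | O-silyl silyl enol ether of F3 (E/Z mixture) | CCSC(=O)C(C)[C@@H](C(CO[Si](C)(C)C)=CO[Si](C)(C)C)CCC#C[Si](C)(C)C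
F5 | step 9 | ethynyl carbinol from 10 (carbinol epimers) | CCSC(=O)C(C)[C@@H](C1(C(O)C#C)COC(C)(C)OC1)CCC#C[Si](C)(C)C
F6 | step 9 | ethynyl ketone from F5 | CCSC(=O)C(C)[C@@H](C1(C(=O)C#C)COC(C)(C)OC1)CCC#C[Si](C)(C)C
F7 | step 9 | (1R)-ethynyl carbinol (carbinol configured as in 14) | CCSC(=O)C(C)[C@@H](C1([C@H](O)C#C)COC(C)(C)OC1)CCC#C[Si](C)(C)C
F8 | step 17 | 12-O-triisopropylsilyl ether of 27 | C=C1CC[C@@H]2[C@@]3(COC(=O)[C@@]2(C)CCC3)[C@H]1CCO[Si](C(C)C)(C(C)C)C(C)C
F9 | step 17 | methyl 20-hydroxy-12-(triisopropylsilyloxy)-13,14,15,16-tetranorlabd-8(17)-en-19-oate (configuration as in 29) | C=C1CC[C@@H]2[C@](CO)(CCC[C@]2(C)C(=O)OC)[C@H]1CCO[Si](C(C)C)(C(C)C)C(C)C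
F10 | step 17 | methyl 20-oxo-12-(triisopropylsilyloxy)-13,14,15,16-tetranorlabd-8(17)-en-19-oate (configuration as in 31) | C=C1CC[C@@H]2[C@](C=O)(CCC[C@]2(C)C(=O)OC)[C@H]1CCO[Si](C(C)C)(C(C)C)C(C)C
F11 | step 17 | methyl 12-hydroxy-20-oxo-13,14,15,16-tetranorlabd-8(17)-en-19-oate (configuration as in 31) | C=C1CC[C@@H]2[C@](C=O)(CCC[C@]2(C)C(=O)OC)[C@H]1CCO
A1 | alternative 1 | Δ8 decalin methyl ester carrying a glyoxylate on the C20 oxygen (ene precursor) | CC1=C[C@@]2(COC(=O)C=O)CCC[C@](C)(C(=O)OC)[C@@H]2CC1
A2 | alternative 1 | ene product: 8(17)-ene with C11-hydroxy δ-lactone from C12 to the C20 oxygen | C=C1CC[C@@H]2[C@](CO3)(CCC[C@]2(C)C(=O)OC)[C@H]1C(O)C3=O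
A3 | alternative 2 | acyclic (E)-α-formyl trienal with terminal silyloxy diene | COC(=O)[C@@](C)(CCC/C(C=O)=C\CCOCc1ccc(OC)cc1)/C=C/C=C/O[Si](C)(C)C(C)(C)C
A4 | alternative 2 | trans-fused 6-ene with angular aldehyde, 8-silyloxy group and epimeric C9 | CC(C)(C)[Si](C)(C)O[C@H]1C=C[C@@H]2[C@](C=O)(CCC[C@]2(C)C(=O)OC)[C@@H]1CCOCc3ccc(OC)cc3
A5 | alternative 3 | vinylcyclohexene with buta-2,3-dienoate ester on the C20 oxygen | C=CC1=C(COC(=O)C=C=C)CCC[C@]1(C)C(=O)OC
A6 | alternative 3 | 5-ene, 8(17)-ene tricycle with C11 γ-lactone onto the C20 oxygen | C=C1CC=C2[C@](CO3)(CCC[C@]2(C)C(=O)OC)[C@H]1C3=O
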